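## Retrosynthetic overview

1. Target 16 ⇐ enone 15 (catalyst-controlled Corey–Bakshi–Shibata reduction sets the remote C5' carbinol) ⇐ spiro-lactone 12 + isopropenyllithium ⇐ keto-lactone 11 (Wittig).
2. Enabling feature: in the cyclohexane the fully substituted carbons C1 and C4 are para, the C1 oxygen and the C4 bromine are cis, and the C3 chlorine is trans to both. This is the imprint of a 3-endo-chloro-1,4-epoxycyclohexane (7-oxabicyclo[2.2.1]heptane 9) whose C4–O bond is exchanged for C4–Br with retention (TiBr4, relayed by the C3 chlorine).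
3. That oxabicycle ⇐ one enantioselective Diels–Alder reaction of the 2,5-disubstituted furan 4 (C1, C6, C5, C4 and the C1 oxygen) with 2-chloroacrolein 5 (C2 and C3; the formyl group is a traceless activator). It forms C1–C2 and C3–C4 and all three ring stereocentres at once.
4. Furan 4 ⇐ Stetter reaction of 5-methylfurfural 1 with methyl acrylate 2, then ketalisation.
5. Ring order: furan (bought) → carbocycle C1–C6 as the oxa-bridged bicycle (step 3) → bridge opened and temporary δ-lactone closed (step 7) → lactone opened (step 9).

Key step: step 3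

Remark on the chemistry (assumptions): 2-chloroacrolein 5 is taken as a purchasable reagent that is distilled before use. The (S)-configured oxazaborolidinone of step 3 is assumed to select the same dienophile face with furan 4 as in the parent 2-haloacrolein cycloadditions; if not, its enantiomer from (R)-tryptophan is used. Target numbering: ring C1 (C–OH), C2 (CH2), C3 (CHCl), C4 (CBrMe), C5, C6; side chain C1'–C7'.

## Route

Step 1
Reactants: 1 5-methylfuran-2-carbaldehyde (5-methylfurfural); 2 methyl acrylate
Product: 3 methyl 4-(5-methylfuran-2-yl)-4-oxobutanoate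
Conditions: 3-benzyl-5-(2-hydroxyethyl)-4-methylthiazolium chloride (10 mol%), Et3N (0.5 equiv), DMF, 70 °C
Reagents that add atoms: none
Why: Stetter reaction: the thiazolium-derived acyl-anion equivalent of the heteroaromatic aldehyde adds 1,4 to the acrylate, a combination with close precedent for furfurals, and delivers the C2'–C5' chain at the right oxidation levels (ketone at C2', carboxyl at C5') in one step.

Step 2
Reactants: 3 methyl 4-(5-methylfuran-2-yl)-4-oxobutanoate
Product: 4 methyl 3-[2-(5-methylfuran-2-yl)-1,3-dioxolan-2-yl]propanoate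
Conditions: HOCH2CH2OH (5 equiv), pyridinium p-toluenesulfonate (10 mol%), benzene, reflux, azeotropic removal of water
Reagents that add atoms: ethane-1,2-diol, OCCO
Why: Acid-catalysed ketalisation turns the electron-poor 2-acylfuran into an electron-rich 2,5-dialkylfuran that can serve as a diene and places a bulky, inductively electron-withdrawing substituent on the furan carbon that becomes C1, which is what steers the regiochemistry of step 3.

Step 3
Reactants: 4 methyl 3-[2-(5-methylfuran-2-yl)-1,3-dioxolan-2-yl]propanoate; 5 2-chloroprop-2-enal (2-chloroacrolein)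
Product: 6 methyl 3-{2-[(1R,4R,5R)-5-chloro-5-formyl-4-methyl-7-oxabicyclo[2.2.1]hept-2-en-1-yl]-1,3-dioxolan-2-yl}propanoate (5-endo-chloro, 5-exo-formyl)
Conditions: 5 (1.5 equiv), (4S)-2-butyl-4-(1H-indol-3-ylmethyl)-3-(4-methylbenzenesulfonyl)-1,3,2-oxazaborolidin-5-one (20 mol%), CH2Cl2, −78 °C; Et3N quench; crude adduct kept below 0 °C and used at once
Reagents that add atoms: none
Why: The boron Lewis acid binds the formyl oxygen of 5 in its s-cis form and the furan adds in a concerted but asynchronous [4+2] cycloaddition in which the unsubstituted CH2 terminus of the dienophile bonds first; the closest known reaction type is the oxazaborolidinone-catalysed enantioselective Diels–Alder reaction of furan itself with 2-chloro- and 2-bromoacrolein. The carbocycle C1–C6 of the target is closed in the intermolecular suprafacial [4+2] mode across the 2,5-positions of the furan, so that the furan oxygen becomes the 1,4-bridge of a 7-oxabicyclo[2.2.1]heptene. The two bridgehead centres (C1 and C4) are set together by the diene face that is attacked, which the indolylmethyl group of the catalyst dictates by shielding one face of the bound dienophile, and C3 is set by the exo-formyl (endo-chloro) transition state that 2-haloacroleins prefer. The step needs regioselectivity (CH2 to the ketal-bearing furan carbon), which should be secured electronically because the developing positive charge then sits on the methyl-bearing furan carbon and not next to the electron-withdrawing ketal, and sterically because the fully substituted dienophile carbon avoids the bulky dioxolane. It also needs the kinetic adduct to be preserved, which the low temperature and the immediate hydrogenation in step 4 should secure.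

Step 4
Reactants: 6 methyl 3-{2-[(1R,4R,5R)-5-chloro-5-formyl-4-methyl-7-oxabicyclo[2.2.1]hept-2-en-1-yl]-1,3-dioxolan-2-yl}propanoate
Product: 7 methyl 3-{2-[(1S,3R,4R)-3-chloro-3-formyl-4-methyl-7-oxabicyclo[2.2.1]heptan-1-yl]-1,3-dioxolan-2-yl}propanoate (3-endo-chloro, 3-exo-formyl)
Conditions: H2 (1 atm), 5% Rh/Al2O3, EtOAc, 0 °C
Reagents that add atoms: none
Why: Heterogeneous hydrogenation of the strained cis-disubstituted bicyclic alkene is fast at 0 °C, turns C5 and C6 into the methylene groups of the target without creating a stereocentre, and removes the retro-Diels–Alder pathway before any heating, while the hindered aldehyde and the tertiary alkyl chloride should be untouched over Rh/Al2O3.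

Step 5
Reactants: 7 methyl 3-{2-[(1S,3R,4R)-3-chloro-3-formyl-4-methyl-7-oxabicyclo[2.2.1]heptan-1-yl]-1,3-dioxolan-2-yl}propanoate
Product: 8 methyl 3-{2-[(1S,3R,4R)-3-chloro-4-methyl-7-oxabicyclo[2.2.1]heptan-1-yl]-1,3-dioxolan-2-yl}propanoate (3-endo-chloro)
Conditions: tert-dodecanethiol (20 mol%), 1,1'-azobis(cyclohexanecarbonitrile) (20 mol%, in portions), PhCl, 110 °C
Reagents that add atoms: none
Why: Thiol-catalysed radical-chain decarbonylation of an aldehyde: the thiyl radical abstracts the formyl hydrogen, the α-chloro-substituted tertiary acyl radical loses CO rapidly, and the C3 radical should take hydrogen from the thiol on the open exo face (syn to the oxygen bridge, as norbornyl-type radicals do), which keeps chlorine endo, on the face opposite to the oxygen.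

Step 6
Reactants: 8 methyl 3-{2-[(1S,3R,4R)-3-chloro-4-methyl-7-oxabicyclo[2.2.1]heptan-1-yl]-1,3-dioxolan-2-yl}propanoate
Product: 9 methyl 4-[(1S,3R,4R)-3-chloro-4-methyl-7-oxabicyclo[2.2.1]heptan-1-yl]-4-oxobutanoate
Conditions: 2 M aq. HCl–THF (1:2), 45 °C
Reagents that add atoms: water, O
Why: Acid-catalysed ketal hydrolysis unmasks the C2' ketone, which step 7 needs both as a chelating site and to forbid ionisation of the C1–O bond, while the bridged tertiary ether, deactivated by the adjacent ketal or ketone and by the β-chlorine, should survive dilute acid.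

Step 7
Reactants: 9 methyl 4-[(1S,3R,4R)-3-chloro-4-methyl-7-oxabicyclo[2.2.1]heptan-1-yl]-4-oxobutanoate
Product: 11 (6S,8R,9R)-9-bromo-8-chloro-9-methyl-1-oxaspiro[5.5]undecane-2,5-dione, via hydroxy keto ester 10 (not isolated)
Conditions: TiBr4 (2.2 equiv), CH2Cl2, −78 → −30 °C; aq. NaHCO3; then pyridinium p-toluenesulfonate (10 mol%), toluene, 60 °C
Reagents that add atoms: titanium tetrabromide, Br[Ti](Br)(Br)Br
Why: Proposed new method: TiBr4 should chelate the ketone oxygen and the bridging ether oxygen of 9, the C1–O bond cannot ionise because C1 is α to the carbonyl, so heterolysis is expected only at C4–O, where the endo chlorine on C3 lies nearly antiperiplanar to the breaking bond and bridges or shields the lower face of the tertiary cation, and bromide is returned from the titanium bromide ion pair on the face that the oxygen has just left, giving overall retention at C4 (bromine cis to the C1 oxygen, trans to chlorine); the closest known reaction types are the Lewis acid or hydrogen halide cleavage of bridged tertiary ethers of the 1,4-cineole type to 4-halocyclohexanols and the anti capture of β-chloro carbenium (chloronium) ions by bromide; the freed tertiary hydroxyl of 10 then closes onto the methyl ester to the δ-lactone, which protects it for the next two steps.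

Step 8
Reactants: 11 (6S,8R,9R)-9-bromo-8-chloro-9-methyl-1-oxaspiro[5.5]undecane-2,5-dione
Product: 12 (6S,8R,9R)-9-bromo-8-chloro-9-methyl-5-methylidene-1-oxaspiro[5.5]undecan-2-one
Conditions: Ph3PCH3Br (1.3 equiv), KN(SiMe3)2 (1.25 equiv), THF, 0 °C; then 11, −78 → 0 °C
Reagents that add atoms: methylenetriphenylphosphorane, C=P(c1ccccc1)(c1ccccc1)c1ccccc1 (made in the flask from Ph3PCH3Br and KN(SiMe3)2)
Why: Wittig methylenation of the ring ketone should be faster than attack on the lactone carbonyl, and because the lactone masks the tertiary hydroxyl only a slight excess of ylide at low temperature is needed, which limits dehydrobromination of the tertiary bromide.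

Step 9
Reactants: 12 (6S,8R,9R)-9-bromo-8-chloro-9-methyl-5-methylidene-1-oxaspiro[5.5]undecan-2-one; 13 2-bromopropene
Product: 15 6-[(1S,3R,4R)-4-bromo-3-chloro-1-hydroxy-4-methylcyclohexyl]-2-methylhepta-1,6-dien-3-one, via hemiketal 14 (not isolated)
Conditions: 13 (1.5 equiv), t-BuLi (3.0 equiv), Et2O, −78 °C; then 12, THF, −78 °C; AcOH quench at −78 °C
Reagents that add atoms: none
Why: Mono-addition of an alkenyllithium to a δ-lactone: the tetrahedral lithium hemiketal should be stable at −78 °C (its leaving group would be a hindered tertiary alkoxide), so the enone is released only on the cold acidic quench and no second addition occurs, and a vinylic lithium has no driving force to exchange with the tertiary alkyl bromide.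

Step 10
Reactants: 15 6-[(1S,3R,4R)-4-bromo-3-chloro-1-hydroxy-4-methylcyclohexyl]-2-methylhepta-1,6-dien-3-one
Product: 16 (1S,3R,4R)-4-bromo-3-chloro-1-[(5R)-5-hydroxy-6-methylhepta-1,6-dien-2-yl]-4-methylcyclohexan-1-ol (target)
Conditions: (S)-1-methyl-3,3-diphenyltetrahydro-1H,3H-pyrrolo[1,2-c][1,3,2]oxazaborole (20 mol%), catecholborane (2.5 equiv), toluene, −78 °C; aqueous work-up
Reagents that add atoms: none
Why: Corey–Bakshi–Shibata reduction: with the (S)-oxazaborolidine the α-branched isopropenyl group acts as the large substituent, so hydride should be delivered to give the (R)-carbinol purely by catalyst control, and catecholborane at −78 °C reduces the carbonyl 1,2 without hydroborating the two 1,1-disubstituted alkenes.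

## Compound list

1 | 5-methylfuran-2-carbaldehyde (5-methylfurfural) | Cc1ccc(C=O)o1 | starting material
2 | methyl acrylate | C=CC(=O)OC | starting material
3 | methyl 4-(5-methylfuran-2-yl)-4-oxobutanoate | COC(=O)CCC(=O)c1ccc(C)o1 | intermediate
4 | methyl 3-[2-(5-methylfuran-2-yl)-1,3-dioxolan-2-yl]propanoate | COC(=O)CCC1(OCCO1)c1ccc(C)o1 | intermediate
5 | 2-chloroprop-2-enal (2-chloroacrolein) | C=C(Cl)C=O | starting material
6 | methyl 3-{2-[(1R,4R,5R)-5-chloro-5-formyl-4-methyl-7-oxabicyclo[2.2.1]hept-2-en-1-yl]-1,3-dioxolan-2-yl}propanoate (chlorine endo, formyl exo) | COC(=O)CCC1(OCCO1)[C@]2(O3)C=C[C@]3(C)[C@](C=O)(Cl)C2 | intermediate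
7 | methyl 3-{2-[(1S,3R,4R)-3-chloro-3-formyl-4-methyl-7-oxabicyclo[2.2.1]heptan-1-yl]-1,3-dioxolan-2-yl}propanoate (chlorine endo, formyl exo) | COC(=O)CCC1(OCCO1)[C@]2(O3)CC[C@]3(C)[C@](C=O)(Cl)C2 | intermediate
8 | methyl 3-{2-[(1S,3R,4R)-3-chloro-4-methyl-7-oxabicyclo[2.2.1]heptan-1-yl]-1,3-dioxolan-2-yl}propanoate (chlorine endo) | COC(=O)CCC1(OCCO1)[C@]2(O3)CC[C@]3(C)[C@H](Cl)C2 | intermediate
9 | methyl 4-[(1S,3R,4R)-3-chloro-4-methyl-7-oxabicyclo[2.2.1]heptan-1-yl]-4-oxobutanoate (chlorine endo) | COC(=O)CCC(=O)[C@]1(O2)CC[C@]2(C)[C@H](Cl)C1 | intermediate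
10 | methyl 4-[(1S,3R,4R)-4-bromo-3-chloro-1-hydroxy-4-methylcyclohexyl]-4-oxobutanoate (not isolated) | COC(=O)CCC(=O)[C@]1(O)CC[C@@](C)(Br)[C@H](Cl)C1 | intermediate
11 | (6S,8R,9R)-9-bromo-8-chloro-9-methyl-1-oxaspiro[5.5]undecane-2,5-dione | O=C1CCC(=O)[C@]2(O1)CC[C@@](C)(Br)[C@H](Cl)C2 | intermediate
12 | (6S,8R,9R)-9-bromo-8-chloro-9-methyl-5-methylidene-1-oxaspiro[5.5]undecan-2-one | O=C1CCC(=C)[C@]2(O1)CC[C@@](C)(Br)[C@H](Cl)C2 | intermediate
13 | 2-bromopropene | C=C(C)Br | starting material
14 | (6S,8R,9R)-9-bromo-8-chloro-9-methyl-5-methylidene-2-(prop-1-en-2-yl)-1-oxaspiro[5.5]undecan-2-ol, both C2 epimers (not isolated) | C=C(C)C1(O)CCC(=C)[C@]2(O1)CC[C@@](C)(Br)[C@H](Cl)C2 | intermediate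
15 | 6-[(1S,3R,4R)-4-bromo-3-chloro-1-hydroxy-4-methylcyclohexyl]-2-methylhepta-1,6-dien-3-one | C=C(C)C(=O)CCC(=C)[C@]1(O)CC[C@@](C)(Br)[C@H](Cl)C1 | intermediate
16 | (1S,3R,4R)-4-bromo-3-chloro-1-[(5R)-5-hydroxy-6-methylhepta-1,6-dien-2-yl]-4-methylcyclohexan-1-ol | C=C(C)[C@H](O)CCC(=C)[C@]1(O)CC[C@@](C)(Br)[C@H](Cl)C1 | target

## Step count and risks

Total step count: 10. Longest linear sequence: 10 steps (1 → 16).

Steps most likely to fail:

Step 7 (Proposed new method). What may go wrong: loss of stereochemical control at C4 by capture of an open tertiary cation from the chlorine-bearing face, or loss of a proton from the cation in place of bromide capture. Fallback with known chemistry, setting out from 9 and coming back at 11: the ether is opened on purpose with elimination under protic acid (TsOH·H2O, toluene, reflux, azeotropic removal of water and methanol; the acid-catalysed eliminative opening known for 1,4-cineole-type ethers). The freed tertiary hydroxyl is trapped at once as the δ-lactone, which should give (6S,8R)-8-chloro-9-methyl-1-oxaspiro[5.5]undec-9-ene-2,5-dione F1. Markovnikov hydrobromination of this trisubstituted alkene (HBr in AcOH–CH2Cl2, 0 °C) then installs the tertiary bromide, with bromide expected to enter anti to the neighbouring chlorine. Compound 11 is separated from any C9 epimer by chromatography or crystallisation.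

Step 3. What may go wrong: reversal of the cycloaddition before the adduct is secured, or addition of the dienophile to the hindered unsymmetrical furan in the wrong orientation or on the wrong face, so that conversion, regiochemical purity or enantiomeric purity is lost. Fallback, setting out from 3 and coming back at 9: auxiliary control with separation in place of catalyst control.
- Ketone 3 is ketalised with (1R,2R)-1,2-diphenylethane-1,2-diol (pyridinium p-toluenesulfonate, benzene, azeotropic removal of water) to methyl 3-[(4R,5R)-2-(5-methylfuran-2-yl)-4,5-diphenyl-1,3-dioxolan-2-yl]propanoate F2.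
- F2 and 5 are combined without catalyst under high pressure (CH2Cl2, about 12 kbar, room temperature), conditions under which furan cycloadditions are driven forward. The diastereomer methyl 3-{(4R,5R)-2-[(1R,4R,5R)-5-chloro-5-formyl-4-methyl-7-oxabicyclo[2.2.1]hept-2-en-1-yl]-4,5-diphenyl-1,3-dioxolan-2-yl}propanoate F3 is separated from its isomers by chromatography or crystallisation.
- Hydrogenation as in step 4 should give methyl 3-{(4R,5R)-2-[(1S,3R,4R)-3-chloro-3-formyl-4-methyl-7-oxabicyclo[2.2.1]heptan-1-yl]-4,5-diphenyl-1,3-dioxolan-2-yl}propanoate F4.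
- Decarbonylation as in step 5 should give methyl 3-{(4R,5R)-2-[(1S,3R,4R)-3-chloro-4-methyl-7-oxabicyclo[2.2.1]heptan-1-yl]-4,5-diphenyl-1,3-dioxolan-2-yl}propanoate F5.
- Acid hydrolysis as in step 6 releases the diol and gives 9.

Step 9. What may go wrong: collapse of the tetrahedral intermediate before the quench followed by a second addition, or base-induced dehydrobromination of the tertiary bromide by the organolithium. Fallback, setting out from 12 and coming back at 15: the lactone is opened by aminolysis (MeNH(OMe)·HCl, i-PrMgCl, THF, −20 °C) to 4-[(1S,3R,4R)-4-bromo-3-chloro-1-hydroxy-4-methylcyclohexyl]-N-methoxy-N-methylpent-4-enamide F6. The chelated adduct of F6 with isopropenylmagnesium bromide (THF, −20 → 0 °C) cannot add a second time and releases 15 on work-up.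

Further compounds
F1 | step 7 | (6S,8R)-8-chloro-9-methyl-1-oxaspiro[5.5]undec-9-ene-2,5-dione | O=C1CCC(=O)[C@]2(O1)CC=C(C)[C@H](Cl)C2
F2 | step 3 | methyl 3-[(4R,5R)-2-(5-methylfuran-2-yl)-4,5-diphenyl-1,3-dioxolan-2-yl]propanoate | COC(=O)CCC1(O[C@H](c2ccccc2)[C@@H](c2ccccc2)O1)c1ccc(C)o1
F3 | step 3 | methyl 3-{(4R,5R)-2-[(1R,4R,5R)-5-chloro-5-formyl-4-methyl-7-oxabicyclo[2.2.1]hept-2-en-1-yl]-4,5-diphenyl-1,3-dioxolan-2-yl}propanoate | COC(=O)CCC1(O[C@H](c2ccccc2)[C@@H](c2ccccc2)O1)[C@]2(O3)C=C[C@]3(C)[C@](C=O)(Cl)C2
F4 | step 3 | methyl 3-{(4R,5R)-2-[(1S,3R,4R)-3-chloro-3-formyl-4-methyl-7-oxabicyclo[2.2.1]heptan-1-yl]-4,5-diphenyl-1,3-dioxolan-2-yl}propanoate | COC(=O)CCC1(O[C@H](c2ccccc2)[C@@H](c2ccccc2)O1)[C@]2(O3)CC[C@]3(C)[C@](C=O)(Cl)C2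
F5 | step 3 | methyl 3-{(4R,5R)-2-[(1S,3R,4R)-3-chloro-4-methyl-7-oxabicyclo[2.2.1]heptan-1-yl]-4,5-diphenyl-1,3-dioxolan-2-yl}propanoate | COC(=O)CCC1(O[C@H](c2ccccc2)[C@@H](c2ccccc2)O1)[C@]2(O3)CC[C@]3(C)[C@H](Cl)C2
F6 | step 9 | 4-[(1S,3R,4R)-4-bromo-3-chloro-1-hydroxy-4-methylcyclohexyl]-N-methoxy-N-methylpent-4-enamide | CON(C)C(=O)CCC(=C)[C@]1(O)CC[C@@](C)(Br)[C@H](Cl)C1
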